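The constants of this chemistry are not given to me, so I begin from the symmetry of the charge. The two substrates are mirror images, charged equally, and I take a selectivity factor of one as the zero of my scale: each hand then supplies the same share of the conversion. This gives the mirror mark, the left-handed product standing at the asked conversion when the two hands keep pace: 15.0 %, with 35.0 % of left-handed substrate beside it.

| flask | left-handed substrate | right-handed substrate | reagent | free catalyst | remark |
|---|---|---|---|---|---|
| midnight | 0.50 M | 0.50 M | 1 M | 1.9 mM | run made earlier |
| dawn | 0.50 M | 0.50 M | 2.2 M | 1.9 mM | run made earlier |
| winter | 0.50 M | 0.50 M | 1.5 M | 2.8 mM | run made earlier |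
| flask | 0.50 M | 0.50 M | 1.50 M | 1.9 mM |  |

- midnight (time / min: left-handed product / %, left-handed substrate / %): 0.200: 6.7, 43.4; 0.333: 12.1, 39.3; 0.417: 13.1, 36.7; 0.667: 18.9, 31.5; 1.00: 24.5, 25.4; 1.50: 30.4, 19.5; 2.50: 37.3, 13.3
- dawn (time / min: left-handed product / %, left-handed substrate / %): 0.333: 20.4, 29.6; 0.667: 29.4, 20.0; 1.00: 35.7, 13.8; 1.33: 38.9, 10.5; 1.50: 40.5, 10.1; 2.00: 43.4, 6.0; 2.50: 43.8, 5.7
- winter (time / min: left-handed product / %, left-handed substrate / %): 0.200: 14.4, 35.3; 0.333: 20.7, 28.4; 0.667: 32.9, 15.4; 1.33: 43.1, 5.4; 2.50: 48.8, 2.2

(readings scatter by 0.5 percentage points)

- free catalyst is single-handed; left-handed substrate and right-handed substrate are mirror images of each other, charged as a racemate, each of them at the stated concentration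

- apparent order in reagent when 30 % of the left-handed substrate and right-handed substrate together are converted (percent change of the rate of making left-handed product for one percent more reagent charged)
- apparent order in free catalyst when 30 % of the left-handed substrate and right-handed substrate together are converted (percent change of the rate of making left-handed product for one percent more free catalyst charged)
- factor on the rate of making left-handed product when 30 % of the left-handed substrate and right-handed substrate together are converted if reagent is charged twice over

The mark is the same level of left-handed product on every run, so the times to reach it form a ladder. I read them from the readings, with their scatter, from the fastest rung to the slowest: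

winter, between two readings: t = 0.213 min

dawn, on a straight line from zero: t = 0.245 min

midnight, between two readings: t = 0.499 min

Winter gets there first. The mark fixes the left-handed product on each rung, but not the other charges: midnight, dawn and winter are charged with 1 M, 2.2 M and 1.5 M of reagent, and winter with 2.8 mM of free catalyst against 1.9 mM in the other two. Midnight and dawn share their catalyst, so their times give my mean order in reagent:

n = ln(t midnight / t dawn) / ln(c reagent, dawn / c reagent, midnight) = 0.903

Placing the flask on that line gives t = 0.346 min. Setting this against winter gives my order in free catalyst:

m = ln(t flask / t winter) / ln(c free catalyst, winter / c free catalyst, flask) = 1.26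

Doubling the reagent then gives me a factor of 1.87.

The forecast gives 1.05, 1.4 and 2, and it looks elsewhere: “I therefore take 30% conversion as about 30% product, with 20% left-handed substrate remaining.” That product is twice my mark, and its order in reagent stands above mine.

The flask gives 0.96, 1.2 and 1.69.

    free catalyst + left-handed substrate ⇌ catalyst intermediate A (K = 4.05 M⁻¹, k = 69.4 M⁻¹ s⁻¹)
    free catalyst + right-handed substrate ⇌ catalyst intermediate B (K = 8.66 M⁻¹, k = 56.4 M⁻¹ s⁻¹)
    reagent + catalyst intermediate A → free catalyst + left-handed product (k = 13.6 M⁻¹ s⁻¹)
    reagent + catalyst intermediate B → free catalyst + right-handed product (k = 6.63 M⁻¹ s⁻¹)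
    reagent + free catalyst → spent catalyst (k = 0.0204 M⁻¹ s⁻¹)
    reagent → decomposition product (k = 1.68 × 10⁻⁵ s⁻¹)

The flask passes the asked conversion at 0.333 min, close to my 0.346 min, and at 0.300 min it holds 14.3 % of left-handed product and 13.2 % of right-handed product, so the hands do keep pace. A simulated run of this flask without the conversion of catalyst intermediate B to right-handed product makes no right-handed product, so the left hand must supply the whole conversion. The mark there moves to 30.0 %, with 20.0 % of left-handed substrate. With the conversion of catalyst intermediate B to right-handed product taken away, the rate at the asked conversion is 0.235 of the actual one, and the order in reagent falls from 0.96 to 0.35.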